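**Assumption:** the target SMILES carries no stereodescriptor, but its tetra-ortho-substituted biaryl axis is configurationally stable, so the route delivers one atropisomer, taken as (aR). Plain SMILES cannot show the axis, so the descriptor is given in the names. The ligand enantiomer in step 3 is chosen to give (aR).

## Retrosynthetic overview

1. Target 10 comes from the (aR)-2,2'-diallyl biaryl 8 by double Tsuji–Wacker oxidation, with the axis already in place.
2. 8 comes from dibenzostannole 5 by the new step: a Pd-catalysed atroposelective double ring-opening allylation that forms both aryl–CH2 bonds and sets the axis.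
3. 5 comes from racemic dibromide 2 by double Br/Li exchange and ring closure on Me2SnCl2; the freely flipping stannole ring erases the racemic axis.
4. 2 comes from oxidative dehydrodimerisation of 5-bromo-1,2,3-trimethoxybenzene 1, so the biaryl bond is made first.
5. Ring order: both benzene rings come from 1; the only ring formed is the temporary five-membered stannole ring (step 2), opened again in step 3.

## Route

**Step 1**
Reactants: 1 5-bromo-1,2,3-trimethoxybenzene (2 molecules per biaryl)
Product: 2 racemic 2,2'-dibromo-4,4',5,5',6,6'-hexamethoxy-1,1'-biphenyl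
Conditions: PhI(OCOCF3)2 (0.55 equiv), BF3·OEt2 (1.1 equiv), CH2Cl2, −40 °C, 2 h
Reagents that add atoms: none
Why: Non-phenolic oxidative dehydrodimerisation (Kita-type aryl ether coupling through the arene radical cation); the only C–H positions of 1 are the two equivalent ones ortho to Br and para to an outer OMe, so one regioisomer forms, and the twisted product is harder to oxidise than 1, which limits over-coupling.

**Step 2**
Reactants: 2 racemic 2,2'-dibromo-4,4',5,5',6,6'-hexamethoxy-1,1'-biphenyl; 3 dimethyltin dichloride
Product: 5 1,2,3,7,8,9-hexamethoxy-5,5-dimethyl-5H-dibenzo[b,d]stannole, via 2,2'-dilithiobiaryl 4 (not isolated)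
Conditions: t-BuLi (4.2 equiv), THF, −78 °C, 30 min; then Me2SnCl2 (1.05 equiv), slow addition, −78 °C to rt, 0.03 M
Reagents that add atoms: dimethyltin dichloride, C[Sn](C)(Cl)Cl
Why: Double bromine–lithium exchange followed by double salt metathesis at tin is the standard 9-stannafluorene synthesis, and the long C–Sn bonds should let the five-membered ring close despite the two bay methoxy groups (as in bay-substituted cyclic diaryliodonium salts); the racemic axis of 2 is erased because the stannole ring flips freely.

**Step 3**
Reactants: 5 1,2,3,7,8,9-hexamethoxy-5,5-dimethyl-5H-dibenzo[b,d]stannole; 6 allyl tert-butyl carbonate (2.5 equiv)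
Product: 8 (aR)-4,4',5,5',6,6'-hexamethoxy-2,2'-di(prop-2-en-1-yl)-1,1'-biphenyl, via monoallyl tert-butoxystannane 7 (not isolated)
Conditions: Pd2(dba)3 (2.5 mol%), MeO-MOP (6 mol%; the enantiomer that gives atropisomer 8), THF, 40 °C, 16 h, strictly anhydrous
Reagents that add atoms: allyl tert-butyl carbonate, C=CCOC(=O)OC(C)(C)C
Why: Proposed new method: atroposelective double ring-opening Stille allylation of a bay-substituted dibenzostannole — zerovalent palladium carrying the monodentate binaphthyl phosphine ionises the allyl carbonate to a (η3-allyl)Pd(L*) tert-butoxide with loss of CO2, the alkoxide adds to the strained, Lewis-acidic tin centre, and transmetalation cleaves one endocyclic Sn–C(aryl) bond (aryl transfers far faster than methyl); the two helical conformers of 5 interconvert rapidly whereas the ring-opened aryl–Pd species is tetra-ortho-substituted and locked, so the chiral Pd fragment decides the sense in which the rings twist apart (dynamic kinetic asymmetric transformation); C–C reductive elimination gives 7, and a second, axis-retentive Stille allylation of its Ar–SnMe2(OtBu) bond, activated by the next tert-butoxide, gives 8; the closest known reaction types are the Stille allyl–aryl coupling and the catalytic atroposelective ring opening of configurationally labile bridged biaryls (biaryl lactones, cyclic diaryliodonium salts), neither of which has used a dibenzostannole or delivered both ortho substituents in one operation.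

**Step 4**
Reactants: 8 (aR)-4,4',5,5',6,6'-hexamethoxy-2,2'-di(prop-2-en-1-yl)-1,1'-biphenyl
Product: 10 (aR)-1,1'-(4,4',5,5',6,6'-hexamethoxy-[1,1'-biphenyl]-2,2'-diyl)di(propan-2-one), via monoketone 9 (not isolated)
Conditions: PdCl2 (20 mol%), CuCl (40 mol%), O2 (1 atm), DMF/H2O 7:1, rt, 24 h
Reagents that add atoms: water, O
Why: Tsuji–Wacker oxidation: Markovnikov hydroxypalladation of each terminal alkene by water and β-hydride elimination give the methyl ketones under neutral conditions at room temperature, which leave the aryl ethers untouched and lie far below the rotation barrier of the tetra-ortho-substituted axis, so the configuration set in step 3 is kept.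

## Compound list

1 | 5-bromo-1,2,3-trimethoxybenzene | COc1cc(Br)cc(OC)c1OC | starting material
2 | racemic 2,2'-dibromo-4,4',5,5',6,6'-hexamethoxy-1,1'-biphenyl | COc1cc(Br)c(-c2c(Br)cc(OC)c(OC)c2OC)c(OC)c1OC | intermediate
3 | dimethyltin dichloride | C[Sn](C)(Cl)Cl | starting material
4 | racemic 2,2'-dilithio-4,4',5,5',6,6'-hexamethoxy-1,1'-biphenyl (not isolated) | COc1cc([Li])c(-c2c([Li])cc(OC)c(OC)c2OC)c(OC)c1OC | intermediate
5 | 1,2,3,7,8,9-hexamethoxy-5,5-dimethyl-5H-dibenzo[b,d]stannole (rapidly flipping ring, no fixed stereo element) | COc1cc2c(c(OC)c1OC)-c1c(cc(OC)c(OC)c1OC)[Sn]2(C)C | intermediate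
6 | allyl tert-butyl carbonate | C=CCOC(=O)OC(C)(C)C | starting material
7 | (aS)-tert-butoxy[4,4',5,5',6,6'-hexamethoxy-2'-(prop-2-en-1-yl)-[1,1'-biphenyl]-2-yl]dimethylstannane (same sense of twist as 8; the descriptor changes because Sn outranks O; not isolated) | C=CCc1cc(OC)c(OC)c(OC)c1-c1c(cc(OC)c(OC)c1OC)[Sn](C)(C)OC(C)(C)C | intermediate
8 | (aR)-4,4',5,5',6,6'-hexamethoxy-2,2'-di(prop-2-en-1-yl)-1,1'-biphenyl | C=CCc1cc(OC)c(OC)c(OC)c1-c1c(CC=C)cc(OC)c(OC)c1OC | intermediate
9 | (aR)-1-[4,4',5,5',6,6'-hexamethoxy-2'-(prop-2-en-1-yl)-[1,1'-biphenyl]-2-yl]propan-2-one (not isolated) | CC(=O)Cc1cc(OC)c(OC)c(OC)c1-c1c(CC=C)cc(OC)c(OC)c1OC | intermediate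
10 | (aR)-1,1'-(4,4',5,5',6,6'-hexamethoxy-[1,1'-biphenyl]-2,2'-diyl)di(propan-2-one) | COc1cc(CC(C)=O)c(-c2c(CC(C)=O)cc(OC)c(OC)c2OC)c(OC)c1OC | target

## Summary and risks

Total step count: 4. Longest linear sequence: 4 steps (1 → 2 → 5 → 8 → 10).

**Most likely to fail, 1: step 3 (the proposed new method).** The enantioselectivity is untested, the second aryl transfer from the acyclic alkoxystannane may be slow, and the strained stannole may protodestannylate. The fallback uses known chemistry, sets out from 2 and comes back at 8. Dibromide 2 is converted with t-BuLi (THF, −78 °C) into the dilithio species 4, which is allylated with allyl bromide under CuBr·SMe2 catalysis (10 mol%) to give racemic 4,4',5,5',6,6'-hexamethoxy-2,2'-di(prop-2-en-1-yl)-1,1'-biphenyl F1. The atropisomers of F1 are then separated by preparative chromatography on a chiral stationary phase (amylose tris(3,5-dimethylphenylcarbamate), supercritical CO2/MeOH), and the (aR) fraction is 8.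

**Most likely to fail, 2: step 1.** The radical-cation coupling may stall because of the bromine, or run on to terphenyls. The fallback sets out from 1 and comes back at 2. Iodination of 1 with N-iodosuccinimide and catalytic CF3CO2H in MeCN at the only free position type gives 1-bromo-2-iodo-3,4,5-trimethoxybenzene F2. A classical Ullmann homocoupling with activated Cu powder in DMF at 130 °C, selective for the C–I bond over C–Br, then gives 2.

**Most likely to fail, 3: step 4.** Divalent palladium can isomerise the allyl groups into conjugated propenyl arenes, and the second oxidation may lag. The fallback sets out from 8 and comes back at 10. Mukaiyama hydration of both alkenes (Co(acac)2 20 mol%, PhSiH3, O2, THF/i-PrOH, rt) by radical hydrogen-atom transfer gives (aR)-1,1'-(4,4',5,5',6,6'-hexamethoxy-[1,1'-biphenyl]-2,2'-diyl)di(propan-2-ol) F3 as a mixture of carbinol epimers. Oxidation with Dess–Martin periodinane (NaHCO3, CH2Cl2, 0 °C to rt) removes both carbinol stereocentres and gives 10; any ketone already formed in the hydration converges on the same product.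

## Further compounds

F1 | step 3 | racemic 4,4',5,5',6,6'-hexamethoxy-2,2'-di(prop-2-en-1-yl)-1,1'-biphenyl | C=CCc1cc(OC)c(OC)c(OC)c1-c1c(CC=C)cc(OC)c(OC)c1OC
F2 | step 1 | 1-bromo-2-iodo-3,4,5-trimethoxybenzene | COc1cc(Br)c(I)c(OC)c1OC
F3 | step 4 | (aR)-1,1'-(4,4',5,5',6,6'-hexamethoxy-[1,1'-biphenyl]-2,2'-diyl)di(propan-2-ol), mixture of carbinol epimers | CC(O)Cc1cc(OC)c(OC)c(OC)c1-c1c(CC(C)O)cc(OC)c(OC)c1OC
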